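**Retrosynthetic overview**
1. Target ⇐ Δ9(11)-alkene lactol by epoxidation on the exo face of the bicyclo[3.2.1]octene (last C–O bond).
2. Lactol ⇐ cis-fused keto lactone: lactone → lactol, C2 ketone → axial acetate, C15 allylic oxidation, C5 inverted by elimination to the cyclic enol ether and kinetic hydration.
3. Keto lactone ⇐ boronate ester: one palladium-catalysed 7-exo closure forms C9–C10 and the C1–O bond (anti); the C6(=O)–O–C7 ester bridge is the tether and the future oxepane oxygen.
4. Boronate ester ⇐ C–O ester union of two C10 halves: a bicyclo[3.2.1]octenyl boronate alcohol (rings C and D) and racemic 4-oxo-α-cyclogeranic acid (ring A).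
5. Ring order: C (cyclohexanone starting material) → D (gold-catalysed cyclisation); A (Michael/aldol annulation, made separately); oxepane (seco ring B) in the key step; epoxide last.

Numbering and names: kaurane numbering (C1–C20) is used for atoms throughout; "6,7-seco-6,7-olide" is the C6(=O)–O–C7 lactone and "6,7-epoxy-6,7-seco" the C6–O–C7 ether bridge of the oxepane; configuration is carried by the SMILES.

Assumption: where a chiral catalyst or ligand is named, the antipode that gives the drawn configuration is meant, and the lactol carbon C6 is taken as its equilibrating thermodynamic anomer (as drawn).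

**Step 1**
Reactants: 1 tert-butyl 2-oxocyclohexane-1-carboxylate; 2 3-bromoprop-1-yne
Product: 3 tert-butyl (R)-2-oxo-1-(prop-2-yn-1-yl)cyclohexane-1-carboxylate
Conditions: 2 (1.2 equiv), (R,R)-3,4,5-trifluorophenyl-NAS bromide (Maruoka catalyst, 1 mol%), CsOH·H2O, toluene, −40 °C
Reagents that add atoms: none
Why: Asymmetric phase-transfer alkylation, in which the chiral N-spiro ammonium enolate ion pair shields one enolate face so that propargylation sets the quaternary C8 centre, as is established for cyclic β-keto tert-butyl esters.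

**Step 2**
Reactants: 3 tert-butyl (R)-2-oxo-1-(prop-2-yn-1-yl)cyclohexane-1-carboxylate
Product: 4 tert-butyl (R)-2-oxo-1-(prop-2-yn-1-yl)cyclohex-3-ene-1-carboxylate
Conditions: IBX (2.5 equiv), DMSO/fluorobenzene, 75 °C
Reagents that add atoms: none
Why: IBX dehydrogenation of a ketone to the enone, which can only go towards C11 because C8 is quaternary and leaves the C8 stereocentre untouched.

**Step 3**
Reactants: 4 tert-butyl (R)-2-oxo-1-(prop-2-yn-1-yl)cyclohex-3-ene-1-carboxylate
Product: 6 tert-butyl (1R,5S)-6-methylidene-2-oxobicyclo[3.2.1]oct-3-ene-1-carboxylate, via silyl dienol ether 5 (not isolated)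
Conditions: TBSOTf, Et3N, CH2Cl2, 0 °C; then [Au(JohnPhos)(NCMe)]SbF6 (5 mol%), CH2Cl2/MeOH 10:1, rt
Reagents that add atoms: none
Why: Gold-catalysed 5-exo-dig Conia-ene-type carbocyclisation of a silyl enol ether; with the α' carbon blocked, soft enolisation gives the linear dienol ether whose γ-carbon (C13) is the only nucleophilic site that reaches the activated alkyne, and the two-carbon bridge can only span one face so C13 follows from C8.

**Step 4**
Reactants: 6 tert-butyl (1R,5S)-6-methylidene-2-oxobicyclo[3.2.1]oct-3-ene-1-carboxylate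
Product: 8 tert-butyl (1R,5R)-6-methylidene-2-{[(trifluoromethyl)sulfonyl]oxy}bicyclo[3.2.1]oct-2-ene-1-carboxylate, via lithium enolate 7 (not isolated)
Conditions: Li[HB(s-Bu)3], THF, −78 °C; then PhNTf2, −78 → 0 °C
Reagents that add atoms: N-phenylbis(trifluoromethanesulfonimide), O=S(=O)(N(c1ccccc1)S(=O)(=O)C(F)(F)F)C(F)(F)F
Why: Conjugate hydride reduction of the β-unsubstituted, carbonyl-hindered enone followed by O-triflation of the regiodefined enolate (reductive enol triflate formation); no new stereocentre.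

**Step 5**
Reactants: 8 tert-butyl (1R,5R)-6-methylidene-2-{[(trifluoromethyl)sulfonyl]oxy}bicyclo[3.2.1]oct-2-ene-1-carboxylate
Product: 9 (1S,5R)-1-(hydroxymethyl)-6-methylidenebicyclo[3.2.1]oct-2-en-2-yl trifluoromethanesulfonate
Conditions: i-Bu2AlH (3 equiv), CH2Cl2, −78 → 0 °C; aq. potassium sodium tartrate
Reagents that add atoms: none
Why: Hydride reduction of the ester to the neopentyl primary alcohol (C7–OH); the enol triflate and both alkenes are inert to i-Bu2AlH at this temperature.

**Step 6**
Reactants: 9 (1S,5R)-1-(hydroxymethyl)-6-methylidenebicyclo[3.2.1]oct-2-en-2-yl trifluoromethanesulfonate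
Product: 10 [(1R,5R)-6-methylidene-2-(4,4,5,5-tetramethyl-1,3,2-dioxaborolan-2-yl)bicyclo[3.2.1]oct-2-en-1-yl]methanol
Conditions: B2pin2, PdCl2(dppf) (5 mol%), KOAc, dioxane, 80 °C
Reagents that add atoms: bis(pinacolato)diboron, CC1(C)OB(OC1(C)C)B1OC(C)(C)C(C)(C)O1
Why: Miyaura borylation of an alkenyl triflate, which tolerates the free alcohol and is done before the ester union so that no enolisable keto ester meets zerovalent palladium and base.

**Step 7**
Reactants: 11 4-methylpent-3-en-2-one; 12 tert-butyl 3-oxobutanoate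
Product: 13 tert-butyl 2,6,6-trimethyl-4-oxocyclohex-2-ene-1-carboxylate (racemic)
Conditions: KOt-Bu (0.2 equiv), t-BuOH, reflux
Reagents that add atoms: none
Why: Michael addition of the acetoacetate to mesityl oxide followed by intramolecular aldol condensation (Robinson-type annulation, the classical isophorone carboxylate synthesis) builds ring A with the C2 carbonyl, the C1=C10 enone and the C6 carboxyl carbon in place; the C5 centre is racemic and labile.

**Step 8**
Reactants: 13 tert-butyl 2,6,6-trimethyl-4-oxocyclohex-2-ene-1-carboxylate (racemic)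
Product: 14 2,6,6-trimethyl-4-oxocyclohex-2-ene-1-carboxylic acid (racemic)
Conditions: CF3CO2H/CH2Cl2 1:4, 0 °C
Reagents that add atoms: none
Why: Acidolysis of the tert-butyl ester (E1 loss of isobutene) frees the hindered vinylogous β-keto acid without base and without the heat that would decarboxylate it.

**Step 9**
Reactants: 10 [(1R,5R)-6-methylidene-2-(4,4,5,5-tetramethyl-1,3,2-dioxaborolan-2-yl)bicyclo[3.2.1]oct-2-en-1-yl]methanol; 14 2,6,6-trimethyl-4-oxocyclohex-2-ene-1-carboxylic acid (racemic)
Product: 15 [(1R,5R)-6-methylidene-2-(4,4,5,5-tetramethyl-1,3,2-dioxaborolan-2-yl)bicyclo[3.2.1]oct-2-en-1-yl]methyl 2,6,6-trimethyl-4-oxocyclohex-2-ene-1-carboxylate (1:1 C5 epimers)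
Conditions: DCC, DMAP (cat.), CH2Cl2, 0 °C → rt
Reagents that add atoms: none
Why: Steglich esterification forms the C6(=O)–O–C7 bond that joins the two C10 halves and later becomes the oxepane oxygen bridge; the activated vinylogous β-keto acid acylates the hindered alcohol through its ketene-like form, and the C5 epimers are carried on because they interconvert in step 10.

**Step 10**
Reactants: 15 [(1R,5R)-6-methylidene-2-(4,4,5,5-tetramethyl-1,3,2-dioxaborolan-2-yl)bicyclo[3.2.1]oct-2-en-1-yl]methyl 2,6,6-trimethyl-4-oxocyclohex-2-ene-1-carboxylate (1:1 C5 epimers)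
Product: 16 1-acetoxy-2-oxo-6,7-secokaura-9(11),16-dien-6,7-olide (H-5 and 1-OAc both cis to CH3-20)
Conditions: Pd(OCOCF3)2 (10 mol%), t-BuPyOx (12 mol%, enantiomer that gives the required C10 configuration), PhI(OAc)2 (2 equiv), AcOH (5 equiv), ClCH2CH2Cl, 45 °C
Reagents that add atoms: (diacetoxyiodo)benzene, CC(=O)OI(OC(C)=O)c1ccccc1
Why: Proposed new method: the alkenyl boronate transmetalates to the cationic divalent palladium–pyridinooxazoline acetate, syn 7-exo carbopalladation of the β-methyl enone puts C9 on C10 (quaternary centre; face set by the ligand and reinforced by C8, the C5 epimers of 15 interconverting through the dienol so both funnel into the cis-fused ring) and leaves a C1-bound palladium enolate with no β-hydrogen, which PhI(OAc)2 oxidises to tetravalent palladium (or acetoxy-iodanates directly) before acetate displaces the metal from C1 in SN2 fashion, so C9 and OAc end up anti and the acetate is equatorial and cis to CH3-20; the closest known reactions are the palladium–pyridinooxazoline conjugate addition of arylboronic acids to β-substituted cyclic enones (enolate protonated instead of oxidised) and the PhI(OAc)2-driven palladium-catalysed aminoacetoxylation and arylacetoxylation of alkenes.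

**Step 11**
Reactants: 16 1-acetoxy-2-oxo-6,7-secokaura-9(11),16-dien-6,7-olide (H-5 and 1-OAc both cis to CH3-20)
Product: 17 6,7-epoxy-6,7-secokaura-9(11),16-diene-1,2,6-triol (5-epi series; C6 anomers)
Conditions: i-Bu2AlH (6 equiv), CH2Cl2, −78 °C; aq. potassium sodium tartrate
Reagents that add atoms: none
Why: Hydride reduction in which the lactone stops at the lactol (stable aluminium hemiacetal at −78 °C), the acetate is cleaved, and the C2 ketone is reduced by equatorial hydride attack because the axial face is blocked by the two syn-axial methyl groups (CH3-20 and one C4 methyl), giving the axial C2 alcohol cis to CH3-20.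

**Step 12**
Reactants: 17 6,7-epoxy-6,7-secokaura-9(11),16-diene-1,2,6-triol (5-epi series; C6 anomers)
Product: 18 1,2,6-triacetoxy-6,7-epoxy-6,7-secokaura-9(11),16-diene (5-epi series; C6 anomers)
Conditions: Ac2O, DMAP, pyridine, rt
Reagents that add atoms: acetic anhydride, CC(=O)OC(C)=O
Why: DMAP-catalysed peracetylation installs the two ring A acetates of the target and masks the lactol as its anomeric acetate, which protects C6 during the two oxidations that follow.

**Step 13**
Reactants: 18 1,2,6-triacetoxy-6,7-epoxy-6,7-secokaura-9(11),16-diene (5-epi series; C6 anomers)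
Product: 19 1,2,6-triacetoxy-6,7-epoxy-6,7-secokaura-9(11),16-dien-15-ol (5-epi series; C15 configuration not controlled)
Conditions: SeO2 (0.3 equiv), t-BuOOH, CH2Cl2, rt
Reagents that add atoms: tert-butyl hydroperoxide, CC(C)(C)OO; selenium dioxide (catalytic oxygen carrier), O=[Se]=O
Why: Selenium dioxide allylic oxidation (ene reaction then [2,3] shift) of the exocyclic methylene at C15, the standard kauranoid D-ring oxidation; the Δ9(11) alkene has no allylic hydrogen on its more substituted end and is left alone, and the new C15 centre is erased in step 14.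

**Step 14**
Reactants: 19 1,2,6-triacetoxy-6,7-epoxy-6,7-secokaura-9(11),16-dien-15-ol (5-epi series; C15 configuration not controlled)
Product: 20 1,2,6-triacetoxy-6,7-epoxy-6,7-secokaura-9(11),16-dien-15-one (5-epi series; C6 anomers)
Conditions: Dess–Martin periodinane, CH2Cl2, rt
Reagents that add atoms: none
Why: Dess–Martin oxidation of the allylic alcohol to the exo-methylene ketone, done while the lactol is still an anomeric acetate so that it cannot be oxidised back to the lactone.

**Step 15**
Reactants: 20 1,2,6-triacetoxy-6,7-epoxy-6,7-secokaura-9(11),16-dien-15-one (5-epi series; C6 anomers)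
Product: 22 (1R,2S,5R,6R,8R,10R,13R)-1,2-diacetoxy-6,7-epoxy-6-hydroxy-6,7-secokaura-9(11),16-dien-15-one, via cyclic enol ether 21 (not isolated)
Conditions: TMSOTf, i-Pr2NEt, CH2Cl2, −78 → 0 °C; then 0.5 M HCl (aq)/THF, 0 °C
Reagents that add atoms: water, O
Why: Lewis-acid ionisation of the anomeric acetate and E1 loss of H-5 give the C5=C6 enol ether, whose kinetic hydration protonates C5 axially on the face away from the two syn-axial methyl groups (CH3-20 and one C4 methyl), so H-5 ends trans to CH3-20 (the natural trans-fused oxepane) and water closes the lactol.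

**Step 16**
Reactants: 22 (1R,2S,5R,6R,8R,10R,13R)-1,2-diacetoxy-6,7-epoxy-6-hydroxy-6,7-secokaura-9(11),16-dien-15-one
Product: 23 (1R,2S,5R,6R,8S,9S,10S,11R,13S)-1,2-diacetoxy-6,7:9,11-diepoxy-6-hydroxy-6,7-secokaur-16-en-15-one (CNP0224512.1)
Conditions: dimethyldioxirane (1.2 equiv), acetone/CH2Cl2, −20 °C
Reagents that add atoms: dimethyldioxirane, CC1(C)OO1
Why: Electrophilic epoxidation of the only electron-rich alkene (the enone alkene is inert) from the exo face of the bicyclo[3.2.1]octene, away from the C15–C16 two-carbon bridge, which sets C9 and C11 as in the target under neutral conditions that spare the lactol and the acetates.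

**Compound list**
1 | tert-butyl 2-oxocyclohexane-1-carboxylate (racemic) | CC(C)(C)OC(=O)C1CCCCC1=O | starting material
2 | 3-bromoprop-1-yne (propargyl bromide) | C#CCBr | starting material
3 | tert-butyl (R)-2-oxo-1-(prop-2-yn-1-yl)cyclohexane-1-carboxylate | C#CC[C@]1(C(=O)OC(C)(C)C)CCCCC1=O | intermediate
4 | tert-butyl (R)-2-oxo-1-(prop-2-yn-1-yl)cyclohex-3-ene-1-carboxylate | C#CC[C@]1(C(=O)OC(C)(C)C)CCC=CC1=O | intermediate
5 | tert-butyl (R)-2-[(tert-butyldimethylsilyl)oxy]-1-(prop-2-yn-1-yl)cyclohexa-2,4-diene-1-carboxylate | C#CC[C@]1(C(=O)OC(C)(C)C)CC=CC=C1O[Si](C)(C)C(C)(C)C | intermediate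
6 | tert-butyl (1R,5S)-6-methylidene-2-oxobicyclo[3.2.1]oct-3-ene-1-carboxylate | C=C1C[C@@]2(C(=O)OC(C)(C)C)C(=O)C=C[C@@H]1C2 | intermediate
7 | lithium (1R,5R)-1-(tert-butoxycarbonyl)-6-methylidenebicyclo[3.2.1]oct-2-en-2-olate | C=C1C[C@@]2(C(=O)OC(C)(C)C)C([O-])=CC[C@@H]1C2.[Li+] | intermediate
8 | tert-butyl (1R,5R)-6-methylidene-2-{[(trifluoromethyl)sulfonyl]oxy}bicyclo[3.2.1]oct-2-ene-1-carboxylate | C=C1C[C@@]2(C(=O)OC(C)(C)C)C(OS(=O)(=O)C(F)(F)F)=CC[C@@H]1C2 | intermediate
9 | (1S,5R)-1-(hydroxymethyl)-6-methylidenebicyclo[3.2.1]oct-2-en-2-yl trifluoromethanesulfonate | C=C1C[C@@]2(CO)C(OS(=O)(=O)C(F)(F)F)=CC[C@@H]1C2 | intermediate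
10 | [(1R,5R)-6-methylidene-2-(4,4,5,5-tetramethyl-1,3,2-dioxaborolan-2-yl)bicyclo[3.2.1]oct-2-en-1-yl]methanol | C=C1C[C@@]2(CO)C(B3OC(C)(C)C(C)(C)O3)=CC[C@@H]1C2 | intermediate
11 | 4-methylpent-3-en-2-one (mesityl oxide) | CC(C)=CC(C)=O | starting material
12 | tert-butyl 3-oxobutanoate (tert-butyl acetoacetate) | CC(=O)CC(=O)OC(C)(C)C | starting material
13 | tert-butyl 2,6,6-trimethyl-4-oxocyclohex-2-ene-1-carboxylate (racemic) | CC1=CC(=O)CC(C)(C)C1C(=O)OC(C)(C)C | intermediate
14 | 2,6,6-trimethyl-4-oxocyclohex-2-ene-1-carboxylic acid (racemic) | CC1=CC(=O)CC(C)(C)C1C(=O)O | intermediate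
15 | [(1R,5R)-6-methylidene-2-(4,4,5,5-tetramethyl-1,3,2-dioxaborolan-2-yl)bicyclo[3.2.1]oct-2-en-1-yl]methyl 2,6,6-trimethyl-4-oxocyclohex-2-ene-1-carboxylate (1:1 C5 epimers) | C=C1C[C@@]2(COC(=O)C3C(C)=CC(=O)CC3(C)C)C(B3OC(C)(C)C(C)(C)O3)=CC[C@@H]1C2 | intermediate
16 | 1-acetoxy-2-oxo-6,7-secokaura-9(11),16-dien-6,7-olide; C8, C10, C13 as in 23; H-5 and 1-OAc cis to CH3-20 (cis-fused oxepanone) | C=C1C[C@@]23COC(=O)[C@H]4C(C)(C)CC(=O)[C@H](OC(C)=O)[C@@]4(C)C2=CC[C@@H]1C3 | intermediate
17 | 6,7-epoxy-6,7-secokaura-9(11),16-diene-1,2,6-triol; 1-OH, 2-OH and H-5 cis to CH3-20; C6 anomers | C=C1C[C@@]23COC(O)[C@H]4C(C)(C)C[C@H](O)[C@H](O)[C@@]4(C)C2=CC[C@@H]1C3 | intermediate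
18 | 1,2,6-triacetoxy-6,7-epoxy-6,7-secokaura-9(11),16-diene; 5-epi series; C6 anomers | C=C1C[C@@]23COC(OC(C)=O)[C@H]4C(C)(C)C[C@H](OC(C)=O)[C@H](OC(C)=O)[C@@]4(C)C2=CC[C@@H]1C3 | intermediate
19 | 1,2,6-triacetoxy-6,7-epoxy-6,7-secokaura-9(11),16-dien-15-ol; 5-epi series; C6 and C15 not defined | C=C1C(O)[C@@]23COC(OC(C)=O)[C@H]4C(C)(C)C[C@H](OC(C)=O)[C@H](OC(C)=O)[C@@]4(C)C2=CC[C@@H]1C3 | intermediate
20 | 1,2,6-triacetoxy-6,7-epoxy-6,7-secokaura-9(11),16-dien-15-one; 5-epi series; C6 anomers | C=C1C(=O)[C@@]23COC(OC(C)=O)[C@H]4C(C)(C)C[C@H](OC(C)=O)[C@H](OC(C)=O)[C@@]4(C)C2=CC[C@@H]1C3 | intermediate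
21 | 1,2-diacetoxy-6,7-epoxy-6,7-secokaura-5,9(11),16-trien-15-one (cyclic enol ether, C5=C6) | C=C1C(=O)[C@@]23COC=C4C(C)(C)C[C@H](OC(C)=O)[C@H](OC(C)=O)[C@@]4(C)C2=CC[C@@H]1C3 | intermediate
22 | (1R,2S,5R,6R,8R,10R,13R)-1,2-diacetoxy-6,7-epoxy-6-hydroxy-6,7-secokaura-9(11),16-dien-15-one (H-5 trans to CH3-20) | C=C1C(=O)[C@@]23CO[C@@H](O)[C@@H]4C(C)(C)C[C@H](OC(C)=O)[C@H](OC(C)=O)[C@@]4(C)C2=CC[C@@H]1C3 | intermediate
23 | (1R,2S,5R,6R,8S,9S,10S,11R,13S)-1,2-diacetoxy-6,7:9,11-diepoxy-6-hydroxy-6,7-secokaur-16-en-15-one (CNP0224512.1) | C=C1C(=O)[C@@]23CO[C@@H](O)[C@@H]4C(C)(C)C[C@H](OC(C)=O)[C@H](OC(C)=O)[C@@]4(C)[C@]24O[C@@H]4C[C@@H]1C3 | target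

**Step count and risks**
Total: 16 steps. Longest linear sequence: 14 steps (1 → 23 through steps 1–6 and 9–16); ring A acid 14 is a two-step branch.

The three steps most likely to fail:

Step 10 (the proposed new alkenyl-acetoxylation). The hindered alkenyl boronate may transmetalate slowly, the palladium enolate may be protonated before it is oxidised, the oxidant may attack the exocyclic alkene, and the C10 face selectivity is unproven. The fallback uses known reactions only, sets out from 9 (with 14) and comes back to the route at 16. Steglich esterification of 9 with 14 gives the alkenyl triflate ester [(1S,5R)-6-methylidene-2-{[(trifluoromethyl)sulfonyl]oxy}bicyclo[3.2.1]oct-2-en-1-yl]methyl 2,6,6-trimethyl-4-oxocyclohex-2-ene-1-carboxylate F1. Nickel-catalysed reductive conjugate addition of the alkenyl triflate to the enone with silyl trapping (NiCl2(dme), neocuproine, Mn powder, Et3SiCl, DMF) closes the seven-membered ring and gives the regiodefined silyl enol ether 2-(triethylsilyloxy)-6,7-secokaura-1,9(11),16-trien-6,7-olide F2. α-Acetoxylation of this silyl enol ether with PhI(OAc)2 and BF3·OEt2 in CH2Cl2 at −40 °C then gives 16; acetate displaces the iodane that entered on the open face, so the acetate again ends cis to CH3-20.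

Step 3 (gold cyclisation through the γ-carbon of a dienol ether). Protodesilylation back to 4 or poor reach of C13 to the alkyne could stop it. The fallback sets out from 1 and comes back at 6. Compound 1 is alkylated under the step 1 phase-transfer conditions with 2,3-dibromopropene to tert-butyl (R)-1-(2-bromoprop-2-en-1-yl)-2-oxocyclohexane-1-carboxylate F3. IBX as in step 2 gives the enone tert-butyl (R)-1-(2-bromoprop-2-en-1-yl)-2-oxocyclohex-3-ene-1-carboxylate F4. Palladium-catalysed intramolecular γ-alkenylation of its dienolate (Pd2(dba)3, P(t-Bu)3, Cs2CO3, dioxane, 90 °C) closes ring D to 6; only the γ-carbon can reach the alkenylpalladium.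

Step 15 (inversion of C5 by elimination and kinetic hydration). Removal of the hindered H-5 from the oxocarbenium ion may be slow, and the conformational argument for the protonation face may not hold. The fallback sets out from 20 and comes back at 22. Aqueous acetic acid (AcOH/THF/H2O, 40 °C) hydrolyses only the anomeric acetate to the C5-epimeric lactol 1,2-diacetoxy-6,7-epoxy-6-hydroxy-6,7-secokaura-9(11),16-dien-15-one with H-5 cis to CH3-20, F5. C5 is then equilibrated by acid-catalysed enolisation of the ring-opened hydroxy aldehyde (camphorsulfonic acid, wet MeCN, 50 °C), so thermodynamic control of the ring fusion replaces kinetic protonation and leads to 22.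

**Further compounds**
F1 | step 10 | [(1S,5R)-6-methylidene-2-{[(trifluoromethyl)sulfonyl]oxy}bicyclo[3.2.1]oct-2-en-1-yl]methyl 2,6,6-trimethyl-4-oxocyclohex-2-ene-1-carboxylate (C5 epimers) | C=C1C[C@@]2(COC(=O)C3C(C)=CC(=O)CC3(C)C)C(OS(=O)(=O)C(F)(F)F)=CC[C@@H]1C2
F2 | step 10 | 2-(triethylsilyloxy)-6,7-secokaura-1,9(11),16-trien-6,7-olide (H-5 cis to CH3-20) | C=C1C[C@@]23COC(=O)[C@H]4C(C)(C)CC(O[Si](CC)(CC)CC)=C[C@@]4(C)C2=CC[C@@H]1C3
F3 | step 3 | tert-butyl (R)-1-(2-bromoprop-2-en-1-yl)-2-oxocyclohexane-1-carboxylate | C=C(Br)C[C@]1(C(=O)OC(C)(C)C)CCCCC1=O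
F4 | step 3 | tert-butyl (R)-1-(2-bromoprop-2-en-1-yl)-2-oxocyclohex-3-ene-1-carboxylate | C=C(Br)C[C@]1(C(=O)OC(C)(C)C)CCC=CC1=O
F5 | step 15 | 1,2-diacetoxy-6,7-epoxy-6-hydroxy-6,7-secokaura-9(11),16-dien-15-one with H-5 cis to CH3-20 (5-epi-22; C6 anomers) | C=C1C(=O)[C@@]23COC(O)[C@H]4C(C)(C)C[C@H](OC(C)=O)[C@H](OC(C)=O)[C@@]4(C)C2=CC[C@@H]1C3
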